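**Plan**
- The retrosynthesis cuts the two C–C bonds that join each bridge carbon (the CH2 groups on C3 and C5 of the central ring B) to the lateral rings A and C. Both bridge carbons stay with ring B as CH2–SPh arms, and rings A and C are one and the same phenol, needed twice.
- Enabling feature: in rings A and C the bridge is bonded to the only unsubstituted ring carbon (C5 of the lateral butyrophenone), and this carbon is ortho to both phenolic oxygens (on C4 and C6). Either oxygen can therefore hold a sulfonium centre and pass the benzylic carbon on by a [2,3] shift.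
- Forward: ring B is made from phloroglucinol (acylation, two phenylthiomethyl arms from two thiophenol and two formaldehyde, three benzyl ethers). The lateral phenol is made from 2,4,6-trihydroxytoluene (acylation, two benzyl ethers, O-methylation, hydrogenolysis). Two molecules of the lateral phenol are then attached to one molecule of ring B in one flask with no new ring formed, and Raney Ni followed by hydrogenolysis removes sulfur and benzyl groups.
- Stereochemistry: the single (S) centre is bought with (S)-2-methylbutanoic acid and carried through; the two sulfur-bearing bridge carbons made in the key step become CH2 at the end.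

Key step: step 8

Assumption: 2,4,6-trihydroxytoluene (2-methylphloroglucinol) is treated as a catalogue chemical.

**Step 1**
Reactants: 1 phloroglucinol; 2 (S)-2-methylbutanoic acid
Product: 4 (2S)-2-methyl-1-(2,4,6-trihydroxyphenyl)butan-1-one, via (S)-2-methylbutanoyl chloride 3 (not isolated)
Conditions: 2, (COCl)2 (1.05 equiv), DMF (cat.), CH2Cl2, 0 °C → rt, volatiles removed; then 1, AlCl3 (4 equiv), CH2Cl2/MeNO2, 0 °C → rt; aq. HCl work-up
Reagents that add atoms: none
Why: Friedel–Crafts C-acylation of phloroglucinol by the acyl chloride made in the flask, which should stop at one acyl group because the AlCl3-bound ketone is deactivated, and which should keep the α-stereocentre of 2 because neither the acylium ion nor the complexed ketone enolises appreciably at or below room temperature (enantiopurity to be checked by chiral HPLC).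

**Step 2**
Reactants: 4 (2S)-2-methyl-1-(2,4,6-trihydroxyphenyl)butan-1-one; 5 thiophenol (two molecules are taken up per molecule of 4)
Product: 6 (2S)-2-methyl-1-[2,4,6-trihydroxy-3,5-bis(phenylsulfanylmethyl)phenyl]butan-1-one
Conditions: 5 (3 equiv) and 37% aq. CH2O (2.4 equiv) premixed in EtOH, rt; then 4, Et3N (cat.), 60 °C
Reagents that add atoms: formaldehyde (one molecule per arm), C=O; thiophenol 5 (the second molecule), Sc1ccccc1
Why: Mannich-type phenol–formaldehyde–thiol condensation (thiomethylation of phenols) with the balance 4 + 2 PhSH + 2 CH2O → 6 + 2 H2O, in which each of the two equivalent free ring carbons is hydroxymethylated and the ortho-quinone methide that follows is trapped by the excess thiol faster than by a second phloroglucinol ring.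

**Step 3**
Reactants: 6 (2S)-2-methyl-1-[2,4,6-trihydroxy-3,5-bis(phenylsulfanylmethyl)phenyl]butan-1-one
Product: 7 (2S)-1-[2,4,6-tris(benzyloxy)-3,5-bis(phenylsulfanylmethyl)phenyl]-2-methylbutan-1-one
Conditions: BnBr (3.6 equiv), K2CO3 (4 equiv), Bu4NI (cat.), DMF, rt → 45 °C
Reagents that add atoms: benzyl bromide, BrCc1ccccc1
Why: Williamson O-benzylation, favoured over C-alkylation for potassium phenoxides of a fully substituted ring in DMF, with a carbonate base too weak to enolise the hindered aryl ketone and disturb the α-stereocentre.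

**Step 4**
Reactants: 8 2,4,6-trihydroxytoluene
Product: 9 1-(2,4,6-trihydroxy-3-methylphenyl)butan-1-one
Conditions: butanoyl chloride (1.1 equiv), AlCl3 (3.5 equiv), CH2Cl2/MeNO2, 0 °C → rt; aq. HCl work-up
Reagents that add atoms: butanoyl chloride, CCCC(=O)Cl
Why: Friedel–Crafts C-acylation in which the two free ring carbons of 8 are equivalent by symmetry, so only one ketone can form, and the deactivated product resists a second acylation.

**Step 5**
Reactants: 9 1-(2,4,6-trihydroxy-3-methylphenyl)butan-1-one
Product: 10 1-[4,6-bis(benzyloxy)-2-hydroxy-3-methylphenyl]butan-1-one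
Conditions: BnBr (2.1 equiv), K2CO3 (2.3 equiv), DMF, rt
Reagents that add atoms: benzyl bromide, BrCc1ccccc1
Why: Williamson etherification that should take the para hydroxyl and the less hindered ortho hydroxyl, because the hydroxyl wedged between the C-methyl and the butanoyl group sits in the six-membered hydrogen-bond chelate and alkylates last, as in the usual 4,6-di-O-benzylation of phloroacylphenones.

**Step 6**
Reactants: 10 1-[4,6-bis(benzyloxy)-2-hydroxy-3-methylphenyl]butan-1-one
Product: 11 1-[4,6-bis(benzyloxy)-2-methoxy-3-methylphenyl]butan-1-one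
Conditions: MeI (5 equiv), K2CO3 (3 equiv), DMF, 50 °C
Reagents that add atoms: iodomethane, CI
Why: O-methylation of the remaining chelated phenol under forcing Williamson conditions, the standard way to place a methoxy group ortho to an acyl group once the other hydroxyls are masked.

**Step 7**
Reactants: 11 1-[4,6-bis(benzyloxy)-2-methoxy-3-methylphenyl]butan-1-one
Product: 12 1-(4,6-dihydroxy-2-methoxy-3-methylphenyl)butan-1-one (the lateral phenol)
Conditions: H2 (1 atm), 10% Pd/C, EtOAc/MeOH, rt
Reagents that add atoms: none
Why: Neutral hydrogenolysis of the two aryl benzyl ethers over Pd/C, which leaves the aryl ketone and the methyl ether untouched.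

**Step 8**
Reactants: 7 (2S)-1-[2,4,6-tris(benzyloxy)-3,5-bis(phenylsulfanylmethyl)phenyl]-2-methylbutan-1-one; 12 1-(4,6-dihydroxy-2-methoxy-3-methylphenyl)butan-1-one (two molecules are taken up per molecule of 7)
Product: 15 (2S)-1-[2,4,6-tris(benzyloxy)-3,5-bis[(3-butanoyl-2,6-dihydroxy-4-methoxy-5-methylphenyl)(phenylsulfanyl)methyl]phenyl]-2-methylbutan-1-one (mixture of isomers at the two bridge carbons), via bis(chlorosulfonium) salt 13 (not isolated), via bis(aryloxysulfonium) salt 14 (not isolated)
Conditions: 7 (1 equiv), NCS (2.1 equiv), CH2Cl2, −78 → −50 °C; then 12 (3 equiv; two are taken up, the rest recovered), CH2Cl2/THF, −78 °C; then Et3N (5 equiv), −78 °C → rt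
Reagents that add atoms: lateral phenol 12 (the second molecule), CCCC(=O)c1c(O)cc(O)c(C)c1OC
Why: Proposed new method: per molecule of 7, NCS chlorinates both benzylic aryl sulfides at sulfur (13), one phenolic oxygen of each of two molecules of 12 (the free 4-OH or the chelated 6-OH) displaces chloride to give the bis(aryloxysulfonium) salt 14, and Et3N removes a benzylic proton at each sulfonium centre (the S-phenyl group offers no other α-hydrogen) to give ylides that undergo [2,3]-sigmatropic shifts through five-membered transition states, each bonding an ylide carbon to C5 of its phenol as the O–S bond breaks, after which the dienones tautomerise to phenols. The closest known reaction type is the Gassman ortho-alkylation of phenols with a dialkyl sulfide, NCS and Et3N; new here are the benzylic aryl sulfide, the chelated acylresorcinol-type phenol and the twofold operation on one ring. No ring is closed. The two sulfur-bearing stereocentres form without control, which is of no consequence because both become CH2 in step 9. The step needs cross-coupling only and attack at one ring carbon: each bridge is assembled from one sulfide and one phenol so neither partner can homodimerise, both hydroxyls of 12 flank the same single unsubstituted carbon, and ring B is hexasubstituted and ether-protected. A Pummerer-type leak to the thionium ion would alkylate the same carbon of 12 and so converge on 15.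

**Step 9**
Reactants: 15 bis(phenylsulfanyl)-bridged tribenzyl trimer
Product: 17 agrimol B, via agrimol B tribenzyl ether 16 (not isolated)
Conditions: Raney Ni (W-2, washed neutral), EtOH/THF, rt → 50 °C; filter (Celite); then H2 (1 atm), 10% Pd/C, EtOAc/EtOH, rt
Reagents that add atoms: none
Why: Reductive desulfurisation of the two benzylic C–S bonds on Raney Ni followed by hydrogenolysis of the three benzyl ethers over Pd/C, both neutral operations that should spare the methylene bridges, the aryl ketones and the α-stereocentre.

**Compound list**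
1 | phloroglucinol | Oc1cc(O)cc(O)c1 | starting material
2 | (S)-2-methylbutanoic acid | CC[C@H](C)C(=O)O | starting material
3 | (S)-2-methylbutanoyl chloride (formed in the flask) | CC[C@H](C)C(=O)Cl | intermediate
4 | (2S)-2-methyl-1-(2,4,6-trihydroxyphenyl)butan-1-one | CC[C@H](C)C(=O)c1c(O)cc(O)cc1O | intermediate
5 | thiophenol | Sc1ccccc1 | starting material
6 | (2S)-2-methyl-1-[2,4,6-trihydroxy-3,5-bis(phenylsulfanylmethyl)phenyl]butan-1-one | CC[C@H](C)C(=O)c1c(O)c(CSc2ccccc2)c(O)c(CSc2ccccc2)c1O | intermediate
7 | (2S)-1-[2,4,6-tris(benzyloxy)-3,5-bis(phenylsulfanylmethyl)phenyl]-2-methylbutan-1-one | CC[C@H](C)C(=O)c1c(OCc2ccccc2)c(CSc2ccccc2)c(OCc2ccccc2)c(CSc2ccccc2)c1OCc1ccccc1 | intermediate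
8 | 2,4,6-trihydroxytoluene (2-methylbenzene-1,3,5-triol) | Cc1c(O)cc(O)cc1O | starting material
9 | 1-(2,4,6-trihydroxy-3-methylphenyl)butan-1-one | CCCC(=O)c1c(O)cc(O)c(C)c1O | intermediate
10 | 1-[4,6-bis(benzyloxy)-2-hydroxy-3-methylphenyl]butan-1-one | CCCC(=O)c1c(OCc2ccccc2)cc(OCc2ccccc2)c(C)c1O | intermediate
11 | 1-[4,6-bis(benzyloxy)-2-methoxy-3-methylphenyl]butan-1-one | CCCC(=O)c1c(OCc2ccccc2)cc(OCc2ccccc2)c(C)c1OC | intermediate
12 | 1-(4,6-dihydroxy-2-methoxy-3-methylphenyl)butan-1-one (lateral phenol) | CCCC(=O)c1c(O)cc(O)c(C)c1OC | intermediate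
13 | bis(S-chlorosulfonium) bis(succinimidate) of 7, each sulfur carrying Cl, phenyl and the ring B benzylic CH2 (formed in the flask; the N–S bonded ion pair would react alike) | CC[C@H](C)C(=O)c1c(OCc2ccccc2)c(C[S+](Cl)c2ccccc2)c(OCc2ccccc2)c(C[S+](Cl)c2ccccc2)c1OCc1ccccc1.O=C1CCC(=O)[N-]1.O=C1CCC(=O)[N-]1 | intermediate
14 | bis(aryloxysulfonium) dichloride, each sulfur carrying phenyl, the ring B benzylic CH2 and the 4-oxygen of one molecule of 12 (formed in the flask; drawn for capture by the 4-OH) | CC[C@H](C)C(=O)c1c(OCc2ccccc2)c(C[S+](Oc2cc(O)c(C(=O)CCC)c(OC)c2C)c2ccccc2)c(OCc2ccccc2)c(C[S+](Oc2cc(O)c(C(=O)CCC)c(OC)c2C)c2ccccc2)c1OCc1ccccc1.[Cl-].[Cl-] | intermediate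
15 | (2S)-1-[2,4,6-tris(benzyloxy)-3,5-bis[(3-butanoyl-2,6-dihydroxy-4-methoxy-5-methylphenyl)(phenylsulfanyl)methyl]phenyl]-2-methylbutan-1-one, bridge carbons of mixed configuration | CC[C@H](C)C(=O)c1c(OCc2ccccc2)c(C(Sc2ccccc2)c2c(O)c(C)c(OC)c(C(=O)CCC)c2O)c(OCc2ccccc2)c(C(Sc2ccccc2)c2c(O)c(C)c(OC)c(C(=O)CCC)c2O)c1OCc1ccccc1 | intermediate
16 | (2S)-1-[2,4,6-tris(benzyloxy)-3,5-bis[(3-butanoyl-2,6-dihydroxy-4-methoxy-5-methylphenyl)methyl]phenyl]-2-methylbutan-1-one (agrimol B tribenzyl ether, formed in the flask) | CC[C@H](C)C(=O)c1c(OCc2ccccc2)c(Cc2c(O)c(C)c(OC)c(C(=O)CCC)c2O)c(OCc2ccccc2)c(Cc2c(O)c(C)c(OC)c(C(=O)CCC)c2O)c1OCc1ccccc1 | intermediate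
17 | agrimol B, (2S)-1-[3,5-bis[(3-butanoyl-2,6-dihydroxy-4-methoxy-5-methylphenyl)methyl]-2,4,6-trihydroxyphenyl]-2-methylbutan-1-one | CCCC(=O)c1c(O)c(Cc2c(O)c(Cc3c(O)c(C)c(OC)c(C(=O)CCC)c3O)c(O)c(C(=O)[C@@H](C)CC)c2O)c(O)c(C)c1OC | target

**Step count and risks**
Total steps: 9. Longest linear sequence: 6 steps (8 → 9 → 10 → 11 → 12 → 15 → 17); the ring B arm reaches the target in 5.

**Step 8.** The chlorosulfonium ion of a benzylic sulfide may collapse by Pummerer-type loss of HCl before the phenol oxygen is bound, leftover NCS may chlorinate the free ring carbon of 12, or the shift may stall at the crowded ring. The fallback sets out from 7 and returns at 15, using known chemistry only. NCS (2.1 equiv) in CCl4 at room temperature, without phenol or base, should drive the known Pummerer-type α-chlorination of benzyl phenyl sulfides to completion and give the bis(α-chloro sulfide) (2S)-1-[2,4,6-tris(benzyloxy)-3,5-bis[chloro(phenylsulfanyl)methyl]phenyl]-2-methylbutan-1-one F1. After succinimide is filtered off, crude F1 would be added to 12 (3 equiv, two of which are taken up) and ZnCl2 (0.2 equiv) in CH2Cl2 at −40 → 0 °C. The thionium ion released from each arm should alkylate the one free ring carbon of 12 in a Friedel–Crafts reaction, as established for α-chloro sulfides and phenols, to give 15.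

**Step 3.** Three hindered, hydrogen-bonded hydroxyls must be alkylated; benzylation at ring carbon with loss of aromaticity, or base-induced loss of thiophenolate through an ortho-quinone methide, may compete. The fallback sets out from 6 and returns at 17 with an acyl protecting group. O-Acetylation (Ac2O, pyridine, DMAP cat., CH2Cl2, 0 °C → rt) cannot alkylate carbon and should give 2-[(2S)-2-methylbutanoyl]-4,6-bis(phenylsulfanylmethyl)benzene-1,3,5-triyl triacetate F2, whose electron-poorer ring should also slow thionium formation in the next operation. The procedure of step 8 applied to F2 and two molecules of 12 would give the bis(phenylsulfanyl)-bridged ring B triacetate F3. Raney Ni in EtOH would give agrimol B ring B triacetate F4, and acid-catalysed methanolysis (HCl in MeOH, rt) would give 17.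

**Step 9.** The non-chelated, benzyl-flanked ketone of ring B may be reduced on the Raney Ni surface, C–S cleavage may be incomplete at the crowded bridge carbons, or residual sulfur may poison the Pd stage. The fallback sets out from 15 and returns at 17 through 16, which is then isolated. Radical desulfurisation with Bu3SnH (3 equiv) and AIBN (cat.) in toluene at 90 °C cleaves benzylic C–S bonds by a chain process that does not touch ketones and should give 16. After chromatography, H2 over Pd(OH)2/C in EtOAc/EtOH would remove the benzyl ethers and give 17.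

**Further compounds**
F1 | step 8 | (2S)-1-[2,4,6-tris(benzyloxy)-3,5-bis[chloro(phenylsulfanyl)methyl]phenyl]-2-methylbutan-1-one | CC[C@H](C)C(=O)c1c(OCc2ccccc2)c(C(Cl)Sc2ccccc2)c(OCc2ccccc2)c(C(Cl)Sc2ccccc2)c1OCc1ccccc1
F2 | step 3 | 2-[(2S)-2-methylbutanoyl]-4,6-bis(phenylsulfanylmethyl)benzene-1,3,5-triyl triacetate | CC[C@H](C)C(=O)c1c(OC(C)=O)c(CSc2ccccc2)c(OC(C)=O)c(CSc2ccccc2)c1OC(C)=O
F3 | step 3 | bis(phenylsulfanyl)-bridged ring B triacetate, 2-[(2S)-2-methylbutanoyl]-4,6-bis[(3-butanoyl-2,6-dihydroxy-4-methoxy-5-methylphenyl)(phenylsulfanyl)methyl]benzene-1,3,5-triyl triacetate | CC[C@H](C)C(=O)c1c(OC(C)=O)c(C(Sc2ccccc2)c2c(O)c(C)c(OC)c(C(=O)CCC)c2O)c(OC(C)=O)c(C(Sc2ccccc2)c2c(O)c(C)c(OC)c(C(=O)CCC)c2O)c1OC(C)=O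
F4 | step 3 | agrimol B ring B triacetate, 2-[(2S)-2-methylbutanoyl]-4,6-bis[(3-butanoyl-2,6-dihydroxy-4-methoxy-5-methylphenyl)methyl]benzene-1,3,5-triyl triacetate | CC[C@H](C)C(=O)c1c(OC(C)=O)c(Cc2c(O)c(C)c(OC)c(C(=O)CCC)c2O)c(OC(C)=O)c(Cc2c(O)c(C)c(OC)c(C(=O)CCC)c2O)c1OC(C)=O
F0 | step 9 | none | none
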